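**Plan**
- Positions are numbered as in the avarane/clerodane series: C4 carries the =CH2, C5 (Me) and C10 (H) are the ring-fusion carbons, C8 carries Me, C9 carries Me and the benzyl group. After removing the sulfate and protecting groups and re-oxygenating C2, the retrosynthesis cuts C2–C3 and the ring-fusion bond C5–C10, which opens both rings at once.
- Enabling feature: ring A is a 3-methylenecyclohexane. Its C3–C4(=CH2)–C5 triad, with C5 quaternary and methyl-bearing, is the footprint of a Me2C=C(Me) group that has served twice as an ene donor. Its C10–C1–C2 triad is the footprint of an (E)-enal. The precursor is therefore the acyclic dienal 18.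
- Forward: (S)-4-methyl-δ-valerolactone carries C8. Two enolate alkylations (MeI, then the benzylic bromide 5) set C9. Lactone opening, a Negishi coupling (C5–C6) and a Wittig reaction give 18.
- One Me2AlCl-triggered cascade closes ring B (conjugate ene, C5–C10) and then ring A (type II carbonyl-ene, C2–C3), installing the exocyclic alkene directly. The C2–OH is then removed by Barton–McCombie deoxygenation.
- Stereochemistry: C8 from the chiral pool, C9 by 1,2-induction in the lactone enolate, C5 and C10 by a chair transition state steered by C8/C9.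
- Endgame: aryl chloride to CH2OH, differentiation of the catechol, sulfation of the hindered phenol, fluoride deprotection.

Key step: step 13

Assumption and notation: the target is drawn as the free aryl hydrogen sulfate; 26 and 27 would be handled as sodium salts and are written in the neutral form. Ar = 5-chloro-2,3-bis[(triisopropylsilyl)oxy]phenyl; "decalyl" = (1R,2S,4aS,8aS)-1,2,4a-trimethyl-5-methylidenedecahydronaphthalen-1-yl.

Step 1
Reactants: 1 5-chloro-2-hydroxy-3-methoxybenzaldehyde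
Product: 2 5-chloro-2,3-dihydroxybenzaldehyde
Conditions: BBr3, CH2Cl2, −78 °C → rt; H2O
Reagents that add atoms: none
Why: Lewis-acid aryl methyl ether cleavage (bromide attacks the methyl group of the boron-complexed ether) should free the second phenol without touching the aldehyde or the aryl chloride.

Step 2
Reactants: 2 5-chloro-2,3-dihydroxybenzaldehyde
Product: 3 5-chloro-2,3-bis[(triisopropylsilyl)oxy]benzaldehyde (ArCHO)
Conditions: TIPSOTf (2.3 equiv), 2,6-lutidine, CH2Cl2, 0 °C → rt
Reagents that add atoms: triisopropylsilyl trifluoromethanesulfonate CC(C)[Si](C(C)C)(C(C)C)OS(=O)(=O)C(F)(F)F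
Why: Silyl triflate silylation should cap both phenols, including the hydrogen-bonded one, as aryl TIPS ethers that tolerate the enolate, hydride, organozinc, Lewis-acid and aqueous-carbonate steps that follow.

Step 3
Reactants: 3 5-chloro-2,3-bis[(triisopropylsilyl)oxy]benzaldehyde
Product: 4 {5-chloro-2,3-bis[(triisopropylsilyl)oxy]phenyl}methanol (ArCH2OH)
Conditions: NaBH4, THF/EtOH, 0 °C
Reagents that add atoms: none
Why: Borohydride reduction of the aldehyde should give the benzylic alcohol while the hindered aryl silyl ethers stay in place.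

Step 4
Reactants: 4 {5-chloro-2,3-bis[(triisopropylsilyl)oxy]phenyl}methanol
Product: 5 1-(bromomethyl)-5-chloro-2,3-bis[(triisopropylsilyl)oxy]benzene (ArCH2Br)
Conditions: CBr4, PPh3, CH2Cl2, 0 °C
Reagents that add atoms: carbon tetrabromide BrC(Br)(Br)Br
Why: Appel bromination under neutral conditions should give the benzylic bromide without silyl loss.

Step 5
Reactants: 6 (3R)-5-methoxy-3-methyl-5-oxopentanoic acid (methyl hydrogen (R)-3-methylglutarate)
Product: 8 (4S)-4-methyloxan-2-one, via (S)-5-hydroxy-3-methylpentanoic acid 7 (not isolated)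
Conditions: LiBH4, THF, 0 °C → rt; then 2 M HCl, rt
Reagents that add atoms: none
Why: Chemoselective LiBH4 reduction of the ester beside the lithium carboxylate, then acid lactonisation, should give the (S)-lactone because the two arms of the untouched stereocentre exchange their oxidation levels.

Step 6
Reactants: 8 (4S)-4-methyloxan-2-one
Product: 9 (3R,4S)-3,4-dimethyloxan-2-one (trans)
Conditions: LDA (1.05 equiv), THF, −78 °C; MeI, −78 → −40 °C
Reagents that add atoms: iodomethane CI
Why: Lactone enolate alkylation should occur anti to the C4 methyl group; the C3 configuration is of no consequence because C3 is planarised again in step 7.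

Step 7
Reactants: 9 (3R,4S)-3,4-dimethyloxan-2-one; 5 1-(bromomethyl)-5-chloro-2,3-bis[(triisopropylsilyl)oxy]benzene
Product: 10 (3R,4S)-3-(ArCH2)-3,4-dimethyloxan-2-one
Conditions: LDA (1.1 equiv), THF, −78 °C; DMPU; then 5, −78 → −20 °C
Reagents that add atoms: none
Why: Enolate alkylation should form the quaternary centre with the benzyl group trans to the C4 methyl, because A(1,2) strain in the tetrasubstituted enolate holds that methyl pseudoaxial and the electrophile enters from the opposite face.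

Step 8
Reactants: 10 (3R,4S)-3-(ArCH2)-3,4-dimethyloxan-2-one
Product: 11 (2R,3S)-2-(ArCH2)-5-hydroxy-N-methoxy-N,2,3-trimethylpentanamide
Conditions: MeNH(OMe)·HCl (3 equiv), Me3Al (3 equiv), CH2Cl2, 0 °C → rt; Rochelle salt
Reagents that add atoms: N,O-dimethylhydroxylamine hydrochloride CNOC.Cl
Why: Aluminium-amide aminolysis of the lactone should unmask the primary alcohol and place the hindered carbonyl at the Weinreb amide level without touching either stereocentre.

Step 9
Reactants: 11 (2R,3S)-2-(ArCH2)-5-hydroxy-N-methoxy-N,2,3-trimethylpentanamide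
Product: 12 (2R,3S)-2-(ArCH2)-5-iodo-N-methoxy-N,2,3-trimethylpentanamide
Conditions: I2, PPh3, imidazole, CH2Cl2, 0 °C (crude 11 used at once)
Reagents that add atoms: iodine II
Why: Appel-type iodination of the unhindered primary alcohol should proceed cleanly and removes the hydroxyl group that could otherwise re-close the lactone.

Step 10
Reactants: 12 (2R,3S)-2-(ArCH2)-5-iodo-N-methoxy-N,2,3-trimethylpentanamide; 13 2-bromo-3-methylbut-2-ene
Product: 15 (2R,3S)-2-(ArCH2)-N-methoxy-N,2,3,6,7-pentamethyloct-6-enamide, via alkylzinc iodide 14 (not isolated)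
Conditions: Zn dust (TMSCl/BrCH2CH2Br-activated), DMA, 40 °C; then 13, PdCl2(dppf) (5 mol %), THF, 50 °C
Reagents that add atoms: none
Why: Negishi sp3–sp2 cross-coupling of the primary alkylzinc iodide with the alkenyl bromide should form the C5–C6 bond and install the tetrasubstituted alkene, with the Weinreb amide and the aryl chloride inert to zinc and to the dppf–palladium catalyst.

Step 11
Reactants: 15 (2R,3S)-2-(ArCH2)-N-methoxy-N,2,3,6,7-pentamethyloct-6-enamide
Product: 16 (2R,3S)-2-(ArCH2)-2,3,6,7-tetramethyloct-6-enal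
Conditions: DIBAL-H, THF, −78 → 0 °C; Rochelle salt
Reagents that add atoms: none
Why: Weinreb amide reduction should stop at the aldehyde through the chelated tetrahedral intermediate, and the α-quaternary aldehyde cannot epimerise.

Step 12
Reactants: 16 (2R,3S)-2-(ArCH2)-2,3,6,7-tetramethyloct-6-enal; 17 2-(triphenyl-λ5-phosphanylidene)acetaldehyde
Product: 18 (2E,4R,5S)-4-(ArCH2)-4,5,8,9-tetramethyldeca-2,8-dienal
Conditions: toluene, 100 °C
Reagents that add atoms: none
Why: Wittig olefination with the stabilised formyl ylide should give the (E)-enal, and the neopentyl-type product is too hindered to react a second time.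

Step 13
Reactants: 18 (2E,4R,5S)-4-(ArCH2)-4,5,8,9-tetramethyldeca-2,8-dienal
Product: 20 (2R,4aS,7S,8R,8aS)-8-(ArCH2)-4a,7,8-trimethyl-4-methylidenedecahydronaphthalen-2-ol, via monocyclic ene aldehyde 19 (not isolated)
Conditions: Me2AlCl (2.5 equiv), CH2Cl2, −78 → −20 °C; aq. NaHCO3/Rochelle salt
Reagents that add atoms: none
Why: Proposed new method: Me2AlCl complexation makes C10 of the enal electrophilic; the tetrasubstituted alkene attacks through C5 (ring B, 6-exo-trig at the enal C=C, leaving a tertiary cation at C4) and a C4-methyl hydrogen passes to C1 (formal conjugate ene reaction), giving aldehyde 19 with an isopropenyl group on the new quaternary C5. The still-complexed aldehyde should then close ring A by a type II carbonyl-ene reaction (C3–C2 bond, six-membered, exo at the C=O, hydrogen from the remaining methyl to oxygen), which leaves the exocyclic C4=CH2 because C5 bears no hydrogen. The closest known reaction types are the Me2AlCl-promoted sequential ene annulation of alkenes with enals and the type II carbonyl-ene cyclisation to 3-methylenecyclohexanols; new here is an intramolecular first ene step on a tetrasubstituted alkene, so that both rings form in one flask. C5 and C10 should be set in a chair transition state for ring B with the C8 methyl and the C9 benzyl group equatorial and the C9 methyl axial: C5 then places its methyl, not the bulky CMe2 terminus, in the axial site syn to the C9 methyl, and the (E)-enal arm lies equatorial, which gives the trans ring fusion; the C2 carbinol (axial OH expected from the bicyclic ene transition state) is removed later. The step needs the alkene, not the arene, as the nucleophile (the arene is deactivated by Cl, shielded by two OTIPS groups and could only close a strained five-membered ring). It also needs hydrogen transfer to outrun collapse of the C4 cation/aluminium enolate pair to a cyclobutane or dihydropyran (both reversible under the Lewis acid), and it needs the exocyclic alkene, which the cyclic hydrogen transfer and the proton-scavenging Al–Me bonds should secure.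

Step 14
Reactants: 20 (2R,4aS,7S,8R,8aS)-8-(ArCH2)-4a,7,8-trimethyl-4-methylidenedecahydronaphthalen-2-ol
Product: 21 O-[(2R,4aS,7S,8R,8aS)-8-(ArCH2)-4a,7,8-trimethyl-4-methylidenedecahydronaphthalen-2-yl] O-phenyl carbonothioate
Conditions: PhOC(S)Cl, pyridine, DMAP (cat.), CH2Cl2, rt
Reagents that add atoms: O-phenyl carbonochloridothioate S=C(Cl)Oc1ccccc1
Why: Thioacylation of the secondary alcohol under mildly basic conditions should give the Barton–McCombie substrate without affecting the aryl silyl ethers or the exocyclic alkene.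

Step 15
Reactants: 21 O-[(2R,4aS,7S,8R,8aS)-8-(ArCH2)-4a,7,8-trimethyl-4-methylidenedecahydronaphthalen-2-yl] O-phenyl carbonothioate
Product: 22 (1R,2S,4aS,8aS)-1-(ArCH2)-1,2,4a-trimethyl-5-methylidenedecahydronaphthalene
Conditions: Bu3SnH, AIBN (cat.), toluene, 90 °C
Reagents that add atoms: none
Why: Barton–McCombie radical deoxygenation should replace the C2 oxygen by hydrogen, since the stannane does not reduce the aryl chloride and hydrogen transfer to the secondary C2 radical outpaces its reversible 3-exo addition to the exocyclic alkene.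

Step 16
Reactants: 22 (1R,2S,4aS,8aS)-1-(ArCH2)-1,2,4a-trimethyl-5-methylidenedecahydronaphthalene
Product: 23 {3,4-bis[(triisopropylsilyl)oxy]-5-(decalylmethyl)phenyl}methanol
Conditions: AcOCH2BF3K, Pd(OAc)2 (5 mol %), RuPhos (10 mol %), Na2CO3, dioxane/H2O 10:1, 85 °C
Reagents that add atoms: potassium (acetoxymethyl)trifluoroborate CC(=O)OC[B-](F)(F)F.[K+]
Why: Suzuki–Miyaura hydroxymethylation should convert the unhindered, electron-rich aryl chloride into the benzylic alcohol, the acetate being hydrolysed in situ and the hindered aryl TIPS ethers surviving the carbonate base.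

Step 17
Reactants: 23 {3,4-bis[(triisopropylsilyl)oxy]-5-(decalylmethyl)phenyl}methanol
Product: 24 5-(hydroxymethyl)-3-(decalylmethyl)benzene-1,2-diol
Conditions: TBAF, AcOH, THF, 0 °C, argon
Reagents that add atoms: none
Why: Buffered fluoride desilylation should free both phenols without acid, so the exocyclic alkene cannot migrate.

Step 18
Reactants: 24 5-(hydroxymethyl)-3-(decalylmethyl)benzene-1,2-diol
Product: 25 2-[(tert-butyldimethylsilyl)oxy]-4-{[(tert-butyldimethylsilyl)oxy]methyl}-6-(decalylmethyl)phenol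
Conditions: TBSCl (2.1 equiv), imidazole, DMF, 0 °C
Reagents that add atoms: tert-butyldimethylsilyl chloride CC(C)(C)[Si](C)(C)Cl
Why: Chemoselective silylation should take the primary alcohol and the less hindered phenol and leave the phenol flanked by the neopentyl-type benzyl group free, and base-mediated 1,2-silyl migration would funnel any mis-silylated material to the same isomer.

Step 19
Reactants: 25 2-[(tert-butyldimethylsilyl)oxy]-4-{[(tert-butyldimethylsilyl)oxy]methyl}-6-(decalylmethyl)phenol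
Product: 26 2-[(tert-butyldimethylsilyl)oxy]-4-{[(tert-butyldimethylsilyl)oxy]methyl}-6-(decalylmethyl)phenyl hydrogen sulfate
Conditions: SO3·pyridine (4 equiv), pyridine, 40 °C; aq. NaHCO3 (sodium salt)
Reagents that add atoms: sulfur trioxide–pyridine complex O=S(=O)([O-])[n+]1ccccc1
Why: O-Sulfation of the only free hydroxyl group with the small SO3 donor should give the aryl sulfate, which is stable as its salt under the basic conditions.

Step 20
Reactants: 26 2-[(tert-butyldimethylsilyl)oxy]-4-{[(tert-butyldimethylsilyl)oxy]methyl}-6-(decalylmethyl)phenyl hydrogen sulfate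
Product: 27 2-hydroxy-4-(hydroxymethyl)-6-(decalylmethyl)phenyl hydrogen sulfate (target)
Conditions: NH4F, MeOH, rt → 40 °C; reversed-phase isolation as the sodium salt (free acid on cold H+ resin)
Reagents that add atoms: none
Why: Neutral fluoride desilylation should remove the aryl and the primary alkyl TBS ethers while the acid-labile aryl sulfate is never exposed to acid.

**Compound list**
1 | 5-chloro-2-hydroxy-3-methoxybenzaldehyde | O=Cc1cc(Cl)cc(OC)c1O | starting material
2 | 5-chloro-2,3-dihydroxybenzaldehyde | O=Cc1cc(Cl)cc(O)c1O | intermediate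
3 | 5-chloro-2,3-bis[(triisopropylsilyl)oxy]benzaldehyde | O=Cc1cc(Cl)cc(O[Si](C(C)C)(C(C)C)C(C)C)c1O[Si](C(C)C)(C(C)C)C(C)C | intermediate
4 | {5-chloro-2,3-bis[(triisopropylsilyl)oxy]phenyl}methanol | OCc1cc(Cl)cc(O[Si](C(C)C)(C(C)C)C(C)C)c1O[Si](C(C)C)(C(C)C)C(C)C | intermediate
5 | 1-(bromomethyl)-5-chloro-2,3-bis[(triisopropylsilyl)oxy]benzene | BrCc1cc(Cl)cc(O[Si](C(C)C)(C(C)C)C(C)C)c1O[Si](C(C)C)(C(C)C)C(C)C | intermediate
6 | (3R)-5-methoxy-3-methyl-5-oxopentanoic acid | COC(=O)C[C@H](C)CC(=O)O | starting material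
7 | (S)-5-hydroxy-3-methylpentanoic acid | OCC[C@H](C)CC(=O)O | intermediate
8 | (4S)-4-methyloxan-2-one | O=C1OCC[C@H](C)C1 | intermediate
9 | (3R,4S)-3,4-dimethyloxan-2-one | O=C1OCC[C@H](C)[C@H]1C | intermediate
10 | (3R,4S)-3-(ArCH2)-3,4-dimethyloxan-2-one | O=C1OCC[C@H](C)[C@@]1(C)Cc1cc(Cl)cc(O[Si](C(C)C)(C(C)C)C(C)C)c1O[Si](C(C)C)(C(C)C)C(C)C | intermediate
11 | (2R,3S)-2-(ArCH2)-5-hydroxy-N-methoxy-N,2,3-trimethylpentanamide | CON(C)C(=O)[C@](C)(Cc1cc(Cl)cc(O[Si](C(C)C)(C(C)C)C(C)C)c1O[Si](C(C)C)(C(C)C)C(C)C)[C@@H](C)CCO | intermediate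
12 | (2R,3S)-2-(ArCH2)-5-iodo-N-methoxy-N,2,3-trimethylpentanamide | CON(C)C(=O)[C@](C)(Cc1cc(Cl)cc(O[Si](C(C)C)(C(C)C)C(C)C)c1O[Si](C(C)C)(C(C)C)C(C)C)[C@@H](C)CCI | intermediate
13 | 2-bromo-3-methylbut-2-ene | CC(C)=C(C)Br | starting material
14 | {(3S,4R)-4-(ArCH2)-5-[methoxy(methyl)amino]-3,4-dimethyl-5-oxopentyl}zinc iodide | CON(C)C(=O)[C@](C)(Cc1cc(Cl)cc(O[Si](C(C)C)(C(C)C)C(C)C)c1O[Si](C(C)C)(C(C)C)C(C)C)[C@@H](C)CC[Zn]I | intermediate
15 | (2R,3S)-2-(ArCH2)-N-methoxy-N,2,3,6,7-pentamethyloct-6-enamide | CON(C)C(=O)[C@](C)(Cc1cc(Cl)cc(O[Si](C(C)C)(C(C)C)C(C)C)c1O[Si](C(C)C)(C(C)C)C(C)C)[C@@H](C)CCC(C)=C(C)C | intermediate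
16 | (2R,3S)-2-(ArCH2)-2,3,6,7-tetramethyloct-6-enal | O=C[C@](C)(Cc1cc(Cl)cc(O[Si](C(C)C)(C(C)C)C(C)C)c1O[Si](C(C)C)(C(C)C)C(C)C)[C@@H](C)CCC(C)=C(C)C | intermediate
17 | 2-(triphenyl-λ5-phosphanylidene)acetaldehyde | O=CC=P(c1ccccc1)(c1ccccc1)c1ccccc1 | starting material
18 | (2E,4R,5S)-4-(ArCH2)-4,5,8,9-tetramethyldeca-2,8-dienal | O=C/C=C/[C@](C)(Cc1cc(Cl)cc(O[Si](C(C)C)(C(C)C)C(C)C)c1O[Si](C(C)C)(C(C)C)C(C)C)[C@@H](C)CCC(C)=C(C)C | intermediate
19 | 2-[(1S,2R,3S,6S)-2-(ArCH2)-2,3,6-trimethyl-6-(prop-1-en-2-yl)cyclohexyl]acetaldehyde | O=CC[C@H]1[C@](C)(Cc2cc(Cl)cc(O[Si](C(C)C)(C(C)C)C(C)C)c2O[Si](C(C)C)(C(C)C)C(C)C)[C@@H](C)CC[C@]1(C)C(C)=C | intermediate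
20 | (2R,4aS,7S,8R,8aS)-8-(ArCH2)-4a,7,8-trimethyl-4-methylidenedecahydronaphthalen-2-ol | C=C1C[C@H](O)C[C@H]2[C@](C)(Cc3cc(Cl)cc(O[Si](C(C)C)(C(C)C)C(C)C)c3O[Si](C(C)C)(C(C)C)C(C)C)[C@@H](C)CC[C@]12C | intermediate
21 | O-[(2R,4aS,7S,8R,8aS)-8-(ArCH2)-4a,7,8-trimethyl-4-methylidenedecahydronaphthalen-2-yl] O-phenyl carbonothioate | C=C1C[C@H](OC(=S)Oc3ccccc3)C[C@H]2[C@](C)(Cc3cc(Cl)cc(O[Si](C(C)C)(C(C)C)C(C)C)c3O[Si](C(C)C)(C(C)C)C(C)C)[C@@H](C)CC[C@]12C | intermediate
22 | (1R,2S,4aS,8aS)-1-(ArCH2)-1,2,4a-trimethyl-5-methylidenedecahydronaphthalene | C=C1CCC[C@H]2[C@](C)(Cc3cc(Cl)cc(O[Si](C(C)C)(C(C)C)C(C)C)c3O[Si](C(C)C)(C(C)C)C(C)C)[C@@H](C)CC[C@]12C | intermediate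
23 | {3,4-bis[(triisopropylsilyl)oxy]-5-(decalylmethyl)phenyl}methanol | C=C1CCC[C@H]2[C@](C)(Cc3cc(CO)cc(O[Si](C(C)C)(C(C)C)C(C)C)c3O[Si](C(C)C)(C(C)C)C(C)C)[C@@H](C)CC[C@]12C | intermediate
24 | 5-(hydroxymethyl)-3-(decalylmethyl)benzene-1,2-diol | C=C1CCC[C@H]2[C@](C)(Cc3cc(CO)cc(O)c3O)[C@@H](C)CC[C@]12C | intermediate
25 | 2-[(tert-butyldimethylsilyl)oxy]-4-{[(tert-butyldimethylsilyl)oxy]methyl}-6-(decalylmethyl)phenol | C=C1CCC[C@H]2[C@](C)(Cc3cc(CO[Si](C)(C)C(C)(C)C)cc(O[Si](C)(C)C(C)(C)C)c3O)[C@@H](C)CC[C@]12C | intermediate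
26 | 2-[(tert-butyldimethylsilyl)oxy]-4-{[(tert-butyldimethylsilyl)oxy]methyl}-6-(decalylmethyl)phenyl hydrogen sulfate | C=C1CCC[C@H]2[C@](C)(Cc3cc(CO[Si](C)(C)C(C)(C)C)cc(O[Si](C)(C)C(C)(C)C)c3OS(=O)(=O)O)[C@@H](C)CC[C@]12C | intermediate
27 | 2-hydroxy-4-(hydroxymethyl)-6-{[(1R,2S,4aS,8aS)-1,2,4a-trimethyl-5-methylidenedecahydronaphthalen-1-yl]methyl}phenyl hydrogen sulfate | C=C1CCC[C@H]2[C@](C)(Cc3cc(CO)cc(O)c3OS(=O)(=O)O)[C@@H](C)CC[C@]12C | target

**Count and risks**
Total step count: 20. Longest linear sequence: 18 steps (steps 1–4, then 7–20).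

Step 13 (most likely to fail). What may go wrong: attack on the wrong face of the enal at C10 would give the cis-fused decalin. The cascade may also stop after the first ring, or the C4 cation may be diverted into cyclobutane or dihydropyran formation or a 1,2-shift. Fallback, an anionic Michael–aldol annulation that makes the same two bonds by known chemistry, sets out from iodide 12 and comes back at 22. Iodide 12 would alkylate the sodium enolate of allyl 2-methylacetoacetate to give the allyl β-keto ester F1. Pd(PPh3)4/morpholine deallylation–decarboxylation would give the methyl ketone F2 (both epimers at the new methine, which is planarised later). Excess DIBAL-H would give the hydroxy aldehyde F3, and Wittig reaction with 17 the hydroxy enal F4. Dess–Martin oxidation would give the keto enal F5. Pyrrolidinium acetate (or KOH/MeOH) would then bring about Michael addition of the more substituted enol(ate) to the enal and aldol condensation, giving the bicyclic enone F6 under reversible, stereoconvergent conditions. Conjugate reduction with [(Ph3P)CuH]6 would give the saturated ketone F7, and Wittig methylenation (Ph3P=CH2, toluene, 90 °C) would give 22.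

Step 8. What may go wrong: slow aminolysis at the neopentyl-type lactone carbonyl, and re-closure of the ring (relactonisation of 11, or O-alkylative cyclisation of iodide 12 in step 9). Fallback, a reductive opening with temporary protection, sets out from lactone 10 and comes back at aldehyde 16. LiAlH4 would give the diol F8. I2/PPh3/imidazole (1 equiv, 0 °C) would convert only the unhindered primary alcohol, giving the iodo alcohol F9. TESCl/imidazole would give the silyl ether F10. Displacement with lithium bis(3-methylbut-2-en-2-yl)cuprate (from 13, t-BuLi, CuI) would give the alkene F11. PPTS/MeOH would remove the TES group to give the alcohol F12, and Dess–Martin oxidation would give 16.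

Step 18. What may go wrong: poor discrimination between the two phenolic oxygens during silylation, which would place the sulfate on the wrong oxygen in step 19. Fallback, which uses an electronic instead of a steric bias, sets out from benzylic alcohol 23 and comes back at the target 27. MnO2 would give the aldehyde F13. K2CO3/MeOH (1 equiv, 0 °C) should cleave only the silyl ether para to the formyl group, since that oxygen is the best phenoxide leaving group and a 1,2-silyl shift leads to the same product, giving the phenol F14. SO3·pyridine would give the aryl sulfate F15, NaBH4 the benzylic alcohol F16, and TBAF would give 27.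

Further compounds
F1 | step 13 | prop-2-en-1-yl (5S,6R)-2-acetyl-6-(ArCH2)-7-[methoxy(methyl)amino]-2,5,6-trimethyl-7-oxoheptanoate | CON(C)C(=O)[C@](C)(Cc1cc(Cl)cc(O[Si](C(C)C)(C(C)C)C(C)C)c1O[Si](C(C)C)(C(C)C)C(C)C)[C@@H](C)CCC(C)(C(C)=O)C(=O)OCC=C
F2 | step 13 | (2R,3S)-2-(ArCH2)-N-methoxy-N,2,3,6-tetramethyl-7-oxooctanamide | CON(C)C(=O)[C@](C)(Cc1cc(Cl)cc(O[Si](C(C)C)(C(C)C)C(C)C)c1O[Si](C(C)C)(C(C)C)C(C)C)[C@@H](C)CCC(C)C(C)=O
F3 | step 13 | (2R,3S)-2-(ArCH2)-7-hydroxy-2,3,6-trimethyloctanal | O=C[C@](C)(Cc1cc(Cl)cc(O[Si](C(C)C)(C(C)C)C(C)C)c1O[Si](C(C)C)(C(C)C)C(C)C)[C@@H](C)CCC(C)C(C)O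
F4 | step 13 | (2E,4R,5S)-4-(ArCH2)-9-hydroxy-4,5,8-trimethyldec-2-enal | O=C/C=C/[C@](C)(Cc1cc(Cl)cc(O[Si](C(C)C)(C(C)C)C(C)C)c1O[Si](C(C)C)(C(C)C)C(C)C)[C@@H](C)CCC(C)C(C)O
F5 | step 13 | (2E,4R,5S)-4-(ArCH2)-4,5,8-trimethyl-9-oxodec-2-enal | O=C/C=C/[C@](C)(Cc1cc(Cl)cc(O[Si](C(C)C)(C(C)C)C(C)C)c1O[Si](C(C)C)(C(C)C)C(C)C)[C@@H](C)CCC(C)C(C)=O
F6 | step 13 | (4aS,5R,6S,8aS)-5-(ArCH2)-5,6,8a-trimethyl-4a,5,6,7,8,8a-hexahydronaphthalen-1(4H)-one | O=C1C=CC[C@H]2[C@](C)(Cc3cc(Cl)cc(O[Si](C(C)C)(C(C)C)C(C)C)c3O[Si](C(C)C)(C(C)C)C(C)C)[C@@H](C)CC[C@]12C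
F7 | step 13 | (4aS,5R,6S,8aS)-5-(ArCH2)-5,6,8a-trimethyloctahydronaphthalen-1(2H)-one | O=C1CCC[C@H]2[C@](C)(Cc3cc(Cl)cc(O[Si](C(C)C)(C(C)C)C(C)C)c3O[Si](C(C)C)(C(C)C)C(C)C)[C@@H](C)CC[C@]12C
F8 | step 8 | (2R,3S)-2-(ArCH2)-2,3-dimethylpentane-1,5-diol | OC[C@](C)(Cc1cc(Cl)cc(O[Si](C(C)C)(C(C)C)C(C)C)c1O[Si](C(C)C)(C(C)C)C(C)C)[C@@H](C)CCO
F9 | step 8 | (2R,3S)-2-(ArCH2)-5-iodo-2,3-dimethylpentan-1-ol | OC[C@](C)(Cc1cc(Cl)cc(O[Si](C(C)C)(C(C)C)C(C)C)c1O[Si](C(C)C)(C(C)C)C(C)C)[C@@H](C)CCI
F10 | step 8 | triethyl{[(2R,3S)-2-(ArCH2)-5-iodo-2,3-dimethylpentyl]oxy}silane | CC[Si](CC)(CC)OC[C@](C)(Cc1cc(Cl)cc(O[Si](C(C)C)(C(C)C)C(C)C)c1O[Si](C(C)C)(C(C)C)C(C)C)[C@@H](C)CCI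
F11 | step 8 | triethyl{[(2R,3S)-2-(ArCH2)-2,3,6,7-tetramethyloct-6-en-1-yl]oxy}silane | CC[Si](CC)(CC)OC[C@](C)(Cc1cc(Cl)cc(O[Si](C(C)C)(C(C)C)C(C)C)c1O[Si](C(C)C)(C(C)C)C(C)C)[C@@H](C)CCC(C)=C(C)C
F12 | step 8 | (2R,3S)-2-(ArCH2)-2,3,6,7-tetramethyloct-6-en-1-ol | OC[C@](C)(Cc1cc(Cl)cc(O[Si](C(C)C)(C(C)C)C(C)C)c1O[Si](C(C)C)(C(C)C)C(C)C)[C@@H](C)CCC(C)=C(C)C
F13 | step 18 | 3,4-bis[(triisopropylsilyl)oxy]-5-(decalylmethyl)benzaldehyde | C=C1CCC[C@H]2[C@](C)(Cc3cc(C=O)cc(O[Si](C(C)C)(C(C)C)C(C)C)c3O[Si](C(C)C)(C(C)C)C(C)C)[C@@H](C)CC[C@]12C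
F14 | step 18 | 4-hydroxy-3-[(triisopropylsilyl)oxy]-5-(decalylmethyl)benzaldehyde | C=C1CCC[C@H]2[C@](C)(Cc3cc(C=O)cc(O[Si](C(C)C)(C(C)C)C(C)C)c3O)[C@@H](C)CC[C@]12C
F15 | step 18 | 4-formyl-2-[(triisopropylsilyl)oxy]-6-(decalylmethyl)phenyl hydrogen sulfate | C=C1CCC[C@H]2[C@](C)(Cc3cc(C=O)cc(O[Si](C(C)C)(C(C)C)C(C)C)c3OS(=O)(=O)O)[C@@H](C)CC[C@]12C
F16 | step 18 | 4-(hydroxymethyl)-2-[(triisopropylsilyl)oxy]-6-(decalylmethyl)phenyl hydrogen sulfate | C=C1CCC[C@H]2[C@](C)(Cc3cc(CO)cc(O[Si](C(C)C)(C(C)C)C(C)C)c3OS(=O)(=O)O)[C@@H](C)CC[C@]12C
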